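## Structural features

The target is an achiral benzophenone with three rings. Ring A is a 2,4-dihydroxy-6-propylphenyl group, ring B a 2,4-dihydroxyphenyl group, and ring C a 4-hydroxy-2H-pyran-2-one. Rings A and B are joined only through the ketone carbon, and ring B carries at C6 a methylene that ends at C6 of ring C. All four positions ortho to the ketone are substituted (two hydroxyls, the propyl group, the pyranonylmethyl group), so the diaryl ketone is twisted and crowded; there is no stereocentre. Named correctly, ring A is a 4-acyl-5-propylbenzene-1,3-diol: the acyl group lies between the propyl group and one hydroxyl and para to the other, not between the two hydroxyls. The fragile parts are ring C (a vinylogous acid and lactone, nucleophilic at C3, opened by base), the free resorcinol rings (oxidants, electrophiles), and the doubly activated CH2 between rings B and C. The ketone can also condense with its neighbours under forcing acid or base. The real difficulty is the regiocontrolled construction of the fully ortho-substituted ketone between two different resorcinols, together with a late and mild assembly of ring C. The key step exploits the fact that C1 (acyl-bearing) and C2 (propyl-bearing) of ring A are neighbours while the oxygens at C4 and C6 stand 1,3 to each other. Ring A is therefore the dehydrogenated form of a 4-acyl-5-propylcyclohexane-1,3-dione, with C1 and C6 coming from an aroylacetate and C2 to C5 plus the propyl group from hept-3-en-2-one.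

## Logic of the disconnections

**21 to 20.** The four aryl O–CH3 bonds are cut. Free phenols would not survive the strong base of the chain extension or the oxidations, and methyl ethers are already present in 1. Every earlier intermediate becomes a neutral ether. The forward cleavage must spare ring C and the ketone.

**20 to 18 (through 19).** The lactone O1–C2 bond of ring C is cut. Ring C is the most sensitive ring and is therefore formed last, under neutral heating. It is reduced to a masked acetoacetyl unit. The forward step needs clean release of the acylketene and ring closure by the ketone oxygen faster than any intermolecular trapping.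

**18 to 15 and 16.** The bond between the side-chain carbonyl carbon (future C6 of ring C) and the former methyl carbon of 16 (future C5) is cut. Four of the five ring C carbons then come from a purchased building block, and 15 is a plain arylacetic acid. The forward step needs γ-selective C-acylation by an enolizable acyl donor without attack on the diaryl ketone.

**15 to 13 to 12.** The oxidation level of the side-chain terminus is lowered and the O–benzyl bond is cut. An ester or acid at this carbon could not pass the key step, because the aroylacetate enolate would condense with it to a naphthalenediol. A free alcohol would attack the β-dicarbonyl ketone and split it by acyl transfer. The chain is therefore carried as a base-stable benzyl ether. The forward steps need hydrogenolysis that leaves the ketone alone and an oxidation that tolerates four electron-rich aryl ethers.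

**12 to 11 to 10.** One O–CH3 bond is cut, then ring A is taken back to the dione (two hydrogens added, aromaticity given up). This replaces the formation of an aryl–CO bond between two di-ortho-substituted rings by enolate chemistry on a saturated ring. The forward step needs an oxidant that dehydrogenates the dione without touching the benzyl ether or ring B. The sp3 configuration is irrelevant.

**10 to 7 and 8.** The C4–C5 and C2–C3 bonds of the dione are cut (C1–C2 and C5–C6 of ring A). Ring A falls into two carbons of 7 and four carbons plus propyl of 8, with propyl and aroyl placed on adjacent carbons by construction. The forward step needs Michael addition of a hindered donor and then acylation on the ester in preference to aldol closure on the aryl ketone.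

**7 to 6 to 5.** The bond between the benzylic carbon and the α-carbon of the ester is cut, with an oxidation-level change. An aldehyde plus an acetate ester enolate is preferred to acylation by a derivative of a di-ortho-substituted benzoic acid, which would be sluggish. The forward steps need a cold aldol addition and a mild oxidation of an electron-rich benzylic alcohol.

**5 to 3.** The aryl–CHO bond is cut. The position para to one methoxy and ortho to the other is the most nucleophilic accessible site. The forward step needs regioselection against the site between the two methoxy groups.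

**3 to 2 to 1.** The O–benzyl bond is cut and the alcohol is taken back to the ester. This ends at a purchased compound; the forward steps are routine.

## Other disconnections considered

**Alternative 1:** Both benzene rings are cut at once, at C1–C6 and C2–C3 of ring A and the corresponding bonds of ring B. This leaves the ketone carbon flanked by two alkynes, 1-(tert-butyldimethylsilyloxy)deca-3,6-diyn-5-one A1; the silyloxy group has to be part of this diynone. Heating A1 with two equivalents of 1,1-dimethoxy-3-(trimethylsilyloxy)buta-1,3-diene A2, then loss of methanol and mild methanolysis of the aryl silyl ethers, would give {2-[2-(tert-butyldimethylsilyloxy)ethyl]-4-hydroxy-6-methoxyphenyl}(4-hydroxy-2-methoxy-6-propylphenyl)methanone A3.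

- In favour: convergence is very high. The polarization of A2 fixes the regiochemistry, since its CH2 terminus bonds to the alkyl-bearing alkyne carbon, so oxygen arrives ortho and para to the ketone on both rings. The rings emerge aromatic without a separate oxidation.
- Against: A1 is a cross-conjugated double acceptor prone to polymerization. After the first ring has formed, the remaining ynone is attached to a twisted, di-ortho-substituted aryl ketone, so the second cycloaddition has to create the fully crowded benzophenone and could stall at the mono-adduct. A2 is moisture-sensitive and could also give open-chain conjugate adducts.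
- Comparison: the chosen plan forms only ring A in its key step and needs an extra dehydrogenation, but rests on robust anionic chemistry. The alternative is the better on step economy, reaching an intermediate comparable to 12 in roughly half the steps, and the equal on regiocontrol. Its weakness is the uncertain second cycloaddition. The end game from A3 would be the same as from 12.

**Alternative 2:** The two aryl–CH2 bonds ortho to the ketone are cut. Bis(2,4-dimethoxyphenyl)methanone A4 would be allylated twice with allyl acetate A5 under [RuCl2(p-cymene)]2 and AgSbF6, the ketone directing metalation to the only free ortho C–H of each ring, to give bis(2-allyl-4,6-dimethoxyphenyl)methanone A6.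

- In favour: the whole diaryl ketone comes from a bulk chemical, two C–C bonds form in one catalytic step, no ring is built, and no side-chain protecting group is needed. On these points it is better than the chosen plan.
- Against: A6 is symmetric and 21 is not. One allyl group must be reduced to propyl and the other cut down to a two-carbon acyl chain, which can only be done statistically. Cyclometalation needs the ketone coplanar with the ring, which becomes harder after the first allylation. Migration of the double bond into conjugation is a likely side path. The oxidative cleavage must be done on very electron-rich rings.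
- Comparison: the chosen plan has the two rings different from the start (ring B from 1, ring A from 8), so no desymmetrization is needed. Mechanistically the alternative replaces stoichiometric enolate chemistry by C–H activation. Its step count to the benzophenone is lower, but the statistical step and the loss of a carbon offset that gain.

**Alternative 3:** Ring B is cut at the bonds to its CH carbon and to its ester-bearing carbon. Methyl 2-[2-(benzyloxy)ethyl]-7-methoxy-4-oxo-5-propyl-4H-chromene-3-carboxylate A7, activated by (CH3)3SiOSO2CF3, would take up the terminal carbon of 1-tert-butoxy-1,3-bis(trimethylsilyloxy)buta-1,3-diene A8 at C2. The pyranone ring would then open and the central diene carbon would acylate on the former 3-ester, giving tert-butyl 4-[2-(benzyloxy)ethyl]-2,6-dihydroxy-3-(2-hydroxy-4-methoxy-6-propylbenzoyl)benzoate A9.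

- In favour: ring B is built with both oxygens in place and emerges aromatic without an oxidation step, which is better than the chosen plan on that point. The crowded ketone is never formed by an intermolecular acylation.
- Against: to put the benzyloxyethyl chain ortho to the ketone, A7 must carry it at C2. The conjugate addition then has to create a fully substituted carbon, which is much harder than with a chromone unsubstituted at C2. A7 itself requires a ring A ortho-hydroxyaryl ketone with the propyl group already placed, so the regiochemical problem of ring A is only moved. A9 carries a surplus ester that must be removed by acidolysis and decarboxylation, and it has four differently substituted oxygens that need a further protection step.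
- Comparison: the chosen plan builds ring A and buys ring B, the alternative does the reverse. Overall step counts should be similar. The chosen plan carries one uniform set of methyl ethers, while the alternative is the equal or the better only in avoiding the dehydrogenation.

Key step: step 6

Remark: 10 is drawn as its triketone tautomer and as one enantiomer of the racemate, and step 7 is taken to give the mono-methyl ether 11 as the main product; any unmethylated or doubly methylated companion converges on 12 in step 8.

## Route

Step 1
Reactants: 1 methyl 3,5-dimethoxyphenylacetate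
Product: 2 2-(3,5-dimethoxyphenyl)ethanol
Conditions: LiAlH4, THF, 0 °C → rt; aq. NaOH work-up
Reagents that add atoms: none
Why: Hydride reduction of the ester to the primary alcohol; the aryl methyl ethers are inert and no stereocentre is involved.

Step 2
Reactants: 2 2-(3,5-dimethoxyphenyl)ethanol
Product: 3 1-[2-(benzyloxy)ethyl]-3,5-dimethoxybenzene
Conditions: NaH, BnBr, Bu4NI (cat.), THF, 0 °C → rt
Reagents that add atoms: benzyl bromide, BrCc1ccccc1
Why: Williamson ether synthesis on the sodium alkoxide. The benzyl ether is stable to methoxide, which matters because a free hydroxyethyl group next to the later β-dicarbonyl ketone could attack it and cleave the molecule by acyl transfer.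

Step 3
Reactants: 3 1-[2-(benzyloxy)ethyl]-3,5-dimethoxybenzene
Product: 5 2-[2-(benzyloxy)ethyl]-4,6-dimethoxybenzaldehyde, via aryl iminium chloride 4 (not isolated)
Conditions: POCl3, DMF, 0 → 70 °C; then aq. NaOAc
Reagents that add atoms: N,N-dimethylformamide, CN(C)C=O; water, O
Why: Vilsmeier–Haack formylation. The chloroiminium ion should attack the position para to one methoxy and ortho to the other, because the site between the two methoxy groups is more hindered; 4 is hydrolysed on work-up and the benzyl ether is stable to the reagent.

Step 4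
Reactants: 5 2-[2-(benzyloxy)ethyl]-4,6-dimethoxybenzaldehyde
Product: 6 methyl 3-{2-[2-(benzyloxy)ethyl]-4,6-dimethoxyphenyl}-3-hydroxypropanoate (racemic)
Conditions: CH3CO2CH3, LiN(iPr)2, THF, –78 °C; then 5; aq. NH4Cl at –78 °C
Reagents that add atoms: methyl acetate, COC(C)=O
Why: Aldol addition of the lithium enolate of methyl acetate to a non-enolizable aldehyde. The carbinol centre forms without control (racemic) and is removed in step 5; the cold quench prevents retro-aldol.

Step 5
Reactants: 6 methyl 3-{2-[2-(benzyloxy)ethyl]-4,6-dimethoxyphenyl}-3-hydroxypropanoate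
Product: 7 methyl 3-{2-[2-(benzyloxy)ethyl]-4,6-dimethoxyphenyl}-3-oxopropanoate
Conditions: Dess–Martin periodinane, NaHCO3, CH2Cl2, 0 °C → rt
Reagents that add atoms: none
Why: Dess–Martin oxidation of a β-hydroxy ester to the β-keto ester. The buffer keeps the electron-rich benzylic alcohol from ionizing or dehydrating, and the route avoids activating a di-ortho-substituted benzoic acid.

Step 6
Reactants: 7 methyl 3-{2-[2-(benzyloxy)ethyl]-4,6-dimethoxyphenyl}-3-oxopropanoate; 8 (E)-hept-3-en-2-one
Product: 10 trans-4-{2-[2-(benzyloxy)ethyl]-4,6-dimethoxybenzoyl}-5-propylcyclohexane-1,3-dione (racemic), via acyclic Michael adduct 9 (not isolated)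
Conditions: NaOCH3 (1.5 equiv), CH3OH, rt → 65 °C; then aq. HCl, 0 °C
Reagents that add atoms: none
Why: Methoxide forms the stabilized enolate of 7, which adds to the propyl-bearing β-carbon of 8 (Michael addition) to give 9 and creates the C4–C5 bond of the dione, C1–C2 of ring A. Proton transfer then gives the enolate on the methyl side of the ketone of 9, and this carbon acylates on the methyl ester with loss of methoxide (intramolecular Claisen condensation), creating the C2–C3 bond of the dione, C5–C6 of ring A. The closest known reaction type is the Michael–Claisen annulation of malonates with enones to 6-alkyl-2,4-dioxocyclohexanecarboxylates, with an aroylacetate in place of the malonate. The ring closes in the 6-(enolendo)-exo-trig mode, a favoured one, because the enolate C=C bond lies inside the forming ring and the ester C=O outside it. Deprotonation of the product at C2 to the vinylogous carboxylate drains the reversible Michael and Claisen equilibria towards 10. C5 is set in the Michael step without control (racemic), and C4, flanked by two carbonyl groups, should equilibrate under base to put the aroyl group trans to the propyl group; both centres vanish in step 7. The selectivity needed is acylation on the ester in preference to aldol closure on the aryl ketone, and the two ortho substituents (methoxy and benzyloxyethyl) twist and shield that ketone while the methyl ester stays accessible. The benzyl ether keeps the side-chain oxygen from attacking the β-dicarbonyl unit.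

Step 7
Reactants: 10 trans-4-{2-[2-(benzyloxy)ethyl]-4,6-dimethoxybenzoyl}-5-propylcyclohexane-1,3-dione
Product: 11 {2-[2-(benzyloxy)ethyl]-4,6-dimethoxyphenyl}(2-hydroxy-4-methoxy-6-propylphenyl)methanone
Conditions: I2 (2 equiv), CH3OH, 65 °C; aq. Na2S2O3
Reagents that add atoms: methanol, CO
Why: Oxidative aromatization of a cyclohexane-1,3-dione with iodine in methanol. Methanol should form the enol ether at the less hindered C1 carbonyl, α-iodination and loss of HI supply the missing unsaturation, and tautomerization gives the arene with the chelated ortho hydroxyl free. Both sp3 stereocentres are erased, and under the acidic conditions ring iodination is reversible.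

Step 8
Reactants: 11 {2-[2-(benzyloxy)ethyl]-4,6-dimethoxyphenyl}(2-hydroxy-4-methoxy-6-propylphenyl)methanone
Product: 12 {2-[2-(benzyloxy)ethyl]-4,6-dimethoxyphenyl}(2,4-dimethoxy-6-propylphenyl)methanone
Conditions: CH3I, K2CO3, DMF, 50 °C
Reagents that add atoms: iodomethane, CI
Why: Williamson O-methylation of the hydrogen-bonded phenol. Warm DMF overcomes the chelation, and the step gives all four phenol oxygens the same protecting group.

Step 9
Reactants: 12 {2-[2-(benzyloxy)ethyl]-4,6-dimethoxyphenyl}(2,4-dimethoxy-6-propylphenyl)methanone
Product: 13 [2-(2-hydroxyethyl)-4,6-dimethoxyphenyl](2,4-dimethoxy-6-propylphenyl)methanone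
Conditions: H2 (1 atm), Pd/C, EtOAc–CH3OH, rt
Reagents that add atoms: none
Why: Hydrogenolysis of the benzyl alkyl ether. The diaryl ketone is shielded by four ortho substituents and should not be reduced, and aryl methyl ethers are inert.

Step 10
Reactants: 13 [2-(2-hydroxyethyl)-4,6-dimethoxyphenyl](2,4-dimethoxy-6-propylphenyl)methanone
Product: 15 2-[2-(2,4-dimethoxy-6-propylbenzoyl)-3,5-dimethoxyphenyl]acetic acid, via arylacetaldehyde 14 (not isolated)
Conditions: TEMPO (cat.), PhI(OAc)2, CH3CN–H2O (1:1), rt
Reagents that add atoms: water, O
Why: Oxoammonium-catalysed oxidation of the primary alcohol to aldehyde 14, whose hydrate is oxidized on to the acid in the same pot. The conditions are metal-free and near neutral, so the electron-rich ether rings and the sensitive aldehyde stage are not exposed to strong acid or base.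

Step 11
Reactants: 15 2-[2-(2,4-dimethoxy-6-propylbenzoyl)-3,5-dimethoxyphenyl]acetic acid; 16 2,2,6-trimethyl-4H-1,3-dioxin-4-one
Product: 18 6-{3-[2-(2,4-dimethoxy-6-propylbenzoyl)-3,5-dimethoxyphenyl]-2-oxopropyl}-2,2-dimethyl-4H-1,3-dioxin-4-one, via acyl imidazolide 17 (not isolated)
Conditions: 15, 1,1'-carbonyldiimidazole, THF, rt; added to 16 and LiN(SiMe3)2 (2.5 equiv each), THF, –78 → –40 °C; aq. NH4Cl
Reagents that add atoms: none
Why: Claisen-type C-acylation of the lithium dienolate of 16 at its γ-carbon (the former methyl group) by acyl imidazolide 17. The excess dienolate takes up the acidic proton of the product, and the tetra-ortho-substituted diaryl ketone is too hindered to be attacked at low temperature.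

Step 12
Reactants: 18 6-{3-[2-(2,4-dimethoxy-6-propylbenzoyl)-3,5-dimethoxyphenyl]-2-oxopropyl}-2,2-dimethyl-4H-1,3-dioxin-4-one
Product: 20 6-{[2-(2,4-dimethoxy-6-propylbenzoyl)-3,5-dimethoxyphenyl]methyl}-4-hydroxy-2H-pyran-2-one, via acylketene 19 (not isolated)
Conditions: toluene, 110 °C, high dilution
Reagents that add atoms: none
Why: Thermal cycloreversion of the dioxinone releases acetone and acylketene 19, which is captured by the oxygen of the neighbouring ketone enol to close the 4-hydroxy-2-pyranone. This is the established dioxinone route to 6-substituted 4-hydroxy-2-pyranones, and it runs without acid or base.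

Step 13
Reactants: 20 6-{[2-(2,4-dimethoxy-6-propylbenzoyl)-3,5-dimethoxyphenyl]methyl}-4-hydroxy-2H-pyran-2-one
Product: 21 6-{[2-(2,4-dihydroxy-6-propylbenzoyl)-3,5-dihydroxyphenyl]methyl}-4-hydroxy-2H-pyran-2-one
Conditions: BBr3 (excess), CH2Cl2, –78 °C → rt; then CH3OH, H2O
Reagents that add atoms: none
Why: Lewis-acid cleavage of aryl methyl ethers by BBr3, with bromide attacking the methyl groups. The two ethers ortho to the ketone should cleave fast through chelation and the two para ethers at room temperature, while the pyranone is held as its borate until aqueous work-up.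

## Compound list

1 | methyl 3,5-dimethoxyphenylacetate | COC(=O)Cc1cc(OC)cc(OC)c1 | starting material
2 | 2-(3,5-dimethoxyphenyl)ethanol | OCCc1cc(OC)cc(OC)c1 | intermediate
3 | 1-[2-(benzyloxy)ethyl]-3,5-dimethoxybenzene | COc1cc(CCOCc2ccccc2)cc(OC)c1 | intermediate
4 | N-({2-[2-(benzyloxy)ethyl]-4,6-dimethoxyphenyl}methylidene)-N-methylmethanaminium chloride (not isolated) | C[N+](C)=Cc1c(OC)cc(OC)cc1CCOCc1ccccc1.[Cl-] | intermediate
5 | 2-[2-(benzyloxy)ethyl]-4,6-dimethoxybenzaldehyde | O=Cc1c(OC)cc(OC)cc1CCOCc1ccccc1 | intermediate
6 | methyl 3-{2-[2-(benzyloxy)ethyl]-4,6-dimethoxyphenyl}-3-hydroxypropanoate (racemic) | COC(=O)CC(O)c1c(OC)cc(OC)cc1CCOCc1ccccc1 | intermediate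
7 | methyl 3-{2-[2-(benzyloxy)ethyl]-4,6-dimethoxyphenyl}-3-oxopropanoate | COC(=O)CC(=O)c1c(OC)cc(OC)cc1CCOCc1ccccc1 | intermediate
8 | (E)-hept-3-en-2-one | CCC/C=C/C(C)=O | starting material
9 | methyl 2-{2-[2-(benzyloxy)ethyl]-4,6-dimethoxybenzoyl}-5-oxo-3-propylhexanoate (mixture of diastereomers, not isolated) | CCCC(CC(C)=O)C(C(=O)OC)C(=O)c1c(OC)cc(OC)cc1CCOCc1ccccc1 | intermediate
10 | trans-4-{2-[2-(benzyloxy)ethyl]-4,6-dimethoxybenzoyl}-5-propylcyclohexane-1,3-dione (racemic, one enantiomer drawn) | CCC[C@@H]1CC(=O)CC(=O)[C@H]1C(=O)c1c(OC)cc(OC)cc1CCOCc1ccccc1 | intermediate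
11 | {2-[2-(benzyloxy)ethyl]-4,6-dimethoxyphenyl}(2-hydroxy-4-methoxy-6-propylphenyl)methanone | CCCc1cc(OC)cc(O)c1C(=O)c1c(OC)cc(OC)cc1CCOCc1ccccc1 | intermediate
12 | {2-[2-(benzyloxy)ethyl]-4,6-dimethoxyphenyl}(2,4-dimethoxy-6-propylphenyl)methanone | CCCc1cc(OC)cc(OC)c1C(=O)c1c(OC)cc(OC)cc1CCOCc1ccccc1 | intermediate
13 | [2-(2-hydroxyethyl)-4,6-dimethoxyphenyl](2,4-dimethoxy-6-propylphenyl)methanone | CCCc1cc(OC)cc(OC)c1C(=O)c1c(OC)cc(OC)cc1CCO | intermediate
14 | 2-[2-(2,4-dimethoxy-6-propylbenzoyl)-3,5-dimethoxyphenyl]acetaldehyde (not isolated) | CCCc1cc(OC)cc(OC)c1C(=O)c1c(OC)cc(OC)cc1CC=O | intermediate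
15 | 2-[2-(2,4-dimethoxy-6-propylbenzoyl)-3,5-dimethoxyphenyl]acetic acid | CCCc1cc(OC)cc(OC)c1C(=O)c1c(OC)cc(OC)cc1CC(=O)O | intermediate
16 | 2,2,6-trimethyl-4H-1,3-dioxin-4-one | CC1=CC(=O)OC(C)(C)O1 | starting material
17 | 2-[2-(2,4-dimethoxy-6-propylbenzoyl)-3,5-dimethoxyphenyl]-1-(1H-imidazol-1-yl)ethan-1-one (not isolated) | CCCc1cc(OC)cc(OC)c1C(=O)c1c(OC)cc(OC)cc1CC(=O)n1ccnc1 | intermediate
18 | 6-{3-[2-(2,4-dimethoxy-6-propylbenzoyl)-3,5-dimethoxyphenyl]-2-oxopropyl}-2,2-dimethyl-4H-1,3-dioxin-4-one | CCCc1cc(OC)cc(OC)c1C(=O)c1c(OC)cc(OC)cc1CC(=O)CC1=CC(=O)OC(C)(C)O1 | intermediate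
19 | 6-[2-(2,4-dimethoxy-6-propylbenzoyl)-3,5-dimethoxyphenyl]hex-1-ene-1,3,5-trione (acylketene, not isolated) | CCCc1cc(OC)cc(OC)c1C(=O)c1c(OC)cc(OC)cc1CC(=O)CC(=O)C=C=O | intermediate
20 | 6-{[2-(2,4-dimethoxy-6-propylbenzoyl)-3,5-dimethoxyphenyl]methyl}-4-hydroxy-2H-pyran-2-one | CCCc1cc(OC)cc(OC)c1C(=O)c1c(OC)cc(OC)cc1Cc1cc(O)cc(=O)o1 | intermediate
21 | 6-{[2-(2,4-dihydroxy-6-propylbenzoyl)-3,5-dihydroxyphenyl]methyl}-4-hydroxy-2H-pyran-2-one | CCCc1cc(O)cc(O)c1C(=O)c1c(O)cc(O)cc1Cc1cc(O)cc(=O)o1 | target

## Step count and least certain steps

Total step count: 13. Longest linear sequence: 13 steps (1 to 21); 8 and 16 are purchased.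

**Step 6 (key step).** The hindered enolate of 7 may add only sluggishly to the β-substituted enone, the Michael addition may revert, or ring closure may take the aldol course onto the aryl ketone instead of the Claisen course onto the ester. Fallback, setting out from 5 and giving up the ring-forming disconnection in favour of forming the ring A–carbonyl bond:
- Purchased 5-propylcyclohexane-1,3-dione F1 is converted with CH3OH and TsOH into 3-methoxy-5-propylcyclohex-2-en-1-one F2.
- Its kinetic lithium enolate (LiN(iPr)2, THF, –78 °C, deprotonation at C6) is added to 5 to give the aldol adduct 6-[{2-[2-(benzyloxy)ethyl]-4,6-dimethoxyphenyl}(hydroxy)methyl]-3-methoxy-5-propylcyclohex-2-en-1-one F3.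
- Dess–Martin oxidation should give 6-{2-[2-(benzyloxy)ethyl]-4,6-dimethoxybenzoyl}-3-methoxy-5-propylcyclohex-2-en-1-one F4.
- I2 in CH3OH should dehydrogenate F4, and the route is rejoined at 11.

**Step 7.** Dehydrogenation may stop short, the benzyl ether may be lost to the HI formed, or the electron-rich rings may be iodinated. Fallback, setting out from 10: a halogen-free catalytic dehydrogenation with Pd(O2CCF3)2, 2-(dimethylamino)pyridine and TsOH under O2 in DMSO at 80 °C should give the free resorcinol {2-[2-(benzyloxy)ethyl]-4,6-dimethoxyphenyl}(2,4-dihydroxy-6-propylphenyl)methanone F5. Methylation of both hydroxyls with CH3I and K2CO3 rejoins the route at 12.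

**Step 11.** The dienolate may deprotonate the acidic arylacetyl donor instead of being acylated, or the activated acid may close onto the neighbouring ketone. Fallback, setting out from 13, which changes the bond formation from an acylation to an aldol addition under Lewis acid:
- 13 is oxidized with Dess–Martin periodinane only as far as 14, which is isolated.
- 16 is converted with LiN(SiMe3)2 and (CH3)3SiCl into its silyl dienol ether [(2,2-dimethyl-6-methylidene-6H-1,3-dioxin-4-yl)oxy]trimethylsilane F6.
- A vinylogous Mukaiyama aldol addition of F6 to 14 (BF3·OEt2, CH2Cl2, –78 °C) should give 6-{3-[2-(2,4-dimethoxy-6-propylbenzoyl)-3,5-dimethoxyphenyl]-2-hydroxypropyl}-2,2-dimethyl-4H-1,3-dioxin-4-one F7.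
- Dess–Martin oxidation of F7 rejoins the route at 18.

**Step 13.** Cleavage of the two ethers para to the ketone may remain incomplete, or the Lewis acid may promote condensation between ring C and the ketone. Fallback, setting out from 13, which moves the ether cleavage to a stage without ring C and changes the protecting group:
- BBr3 in CH2Cl2 should give (2,4-dihydroxy-6-propylphenyl)[2,4-dihydroxy-6-(2-hydroxyethyl)phenyl]methanone F8.
- BnBr and K2CO3 in DMF benzylate the four phenols only, to [2,4-bis(benzyloxy)-6-(2-hydroxyethyl)phenyl][2,4-bis(benzyloxy)-6-propylphenyl]methanone F9.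
- Oxidation as in step 10 passes through 2-{3,5-bis(benzyloxy)-2-[2,4-bis(benzyloxy)-6-propylbenzoyl]phenyl}acetaldehyde F10 to 2-{3,5-bis(benzyloxy)-2-[2,4-bis(benzyloxy)-6-propylbenzoyl]phenyl}acetic acid F11.
- Coupling with 16 as in step 11, through the acyl imidazolide 2-{3,5-bis(benzyloxy)-2-[2,4-bis(benzyloxy)-6-propylbenzoyl]phenyl}-1-(1H-imidazol-1-yl)ethan-1-one F12, should give 6-(3-{3,5-bis(benzyloxy)-2-[2,4-bis(benzyloxy)-6-propylbenzoyl]phenyl}-2-oxopropyl)-2,2-dimethyl-4H-1,3-dioxin-4-one F13.
- Thermolysis as in step 12, through the acylketene 6-{3,5-bis(benzyloxy)-2-[2,4-bis(benzyloxy)-6-propylbenzoyl]phenyl}hex-1-ene-1,3,5-trione F14, should give 6-({3,5-bis(benzyloxy)-2-[2,4-bis(benzyloxy)-6-propylbenzoyl]phenyl}methyl)-4-hydroxy-2H-pyran-2-one F15.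
- Hydrogenolysis (H2, Pd/C, EtOAc) under neutral conditions rejoins the route at 21.

**Step 3.** Formylation may go in part to the position between the two methoxy groups. Fallback, setting out from 3: NBS in CH3CN at 0 °C should brominate para to a methoxy group to give 1-[2-(benzyloxy)ethyl]-2-bromo-3,5-dimethoxybenzene F16. Bromine–lithium exchange with n-BuLi in THF at –78 °C gives {2-[2-(benzyloxy)ethyl]-4,6-dimethoxyphenyl}lithium F17, and quenching with DMF rejoins the route at 5.

## Further compounds

F1 | step 6 | 5-propylcyclohexane-1,3-dione | CCCC1CC(=O)CC(=O)C1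
F2 | step 6 | 3-methoxy-5-propylcyclohex-2-en-1-one (racemic) | CCCC1CC(OC)=CC(=O)C1
F3 | step 6 | 6-[{2-[2-(benzyloxy)ethyl]-4,6-dimethoxyphenyl}(hydroxy)methyl]-3-methoxy-5-propylcyclohex-2-en-1-one (mixture of diastereomers) | CCCC1CC(OC)=CC(=O)C1C(O)c1c(OC)cc(OC)cc1CCOCc1ccccc1
F4 | step 6 | 6-{2-[2-(benzyloxy)ethyl]-4,6-dimethoxybenzoyl}-3-methoxy-5-propylcyclohex-2-en-1-one (racemic) | CCCC1CC(OC)=CC(=O)C1C(=O)c1c(OC)cc(OC)cc1CCOCc1ccccc1
F5 | step 7 | {2-[2-(benzyloxy)ethyl]-4,6-dimethoxyphenyl}(2,4-dihydroxy-6-propylphenyl)methanone | CCCc1cc(O)cc(O)c1C(=O)c1c(OC)cc(OC)cc1CCOCc1ccccc1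
F6 | step 11 | [(2,2-dimethyl-6-methylidene-6H-1,3-dioxin-4-yl)oxy]trimethylsilane | C=C1C=C(O[Si](C)(C)C)OC(C)(C)O1
F7 | step 11 | 6-{3-[2-(2,4-dimethoxy-6-propylbenzoyl)-3,5-dimethoxyphenyl]-2-hydroxypropyl}-2,2-dimethyl-4H-1,3-dioxin-4-one (racemic) | CCCc1cc(OC)cc(OC)c1C(=O)c1c(OC)cc(OC)cc1CC(O)CC1=CC(=O)OC(C)(C)O1
F8 | step 13 | (2,4-dihydroxy-6-propylphenyl)[2,4-dihydroxy-6-(2-hydroxyethyl)phenyl]methanone | CCCc1cc(O)cc(O)c1C(=O)c1c(O)cc(O)cc1CCO
F9 | step 13 | [2,4-bis(benzyloxy)-6-(2-hydroxyethyl)phenyl][2,4-bis(benzyloxy)-6-propylphenyl]methanone | CCCc1cc(OCc2ccccc2)cc(OCc2ccccc2)c1C(=O)c1c(OCc2ccccc2)cc(OCc2ccccc2)cc1CCO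
F10 | step 13 | 2-{3,5-bis(benzyloxy)-2-[2,4-bis(benzyloxy)-6-propylbenzoyl]phenyl}acetaldehyde | CCCc1cc(OCc2ccccc2)cc(OCc2ccccc2)c1C(=O)c1c(OCc2ccccc2)cc(OCc2ccccc2)cc1CC=O
F11 | step 13 | 2-{3,5-bis(benzyloxy)-2-[2,4-bis(benzyloxy)-6-propylbenzoyl]phenyl}acetic acid | CCCc1cc(OCc2ccccc2)cc(OCc2ccccc2)c1C(=O)c1c(OCc2ccccc2)cc(OCc2ccccc2)cc1CC(=O)O
F12 | step 13 | 2-{3,5-bis(benzyloxy)-2-[2,4-bis(benzyloxy)-6-propylbenzoyl]phenyl}-1-(1H-imidazol-1-yl)ethan-1-one | CCCc1cc(OCc2ccccc2)cc(OCc2ccccc2)c1C(=O)c1c(OCc2ccccc2)cc(OCc2ccccc2)cc1CC(=O)n1ccnc1
F13 | step 13 | 6-(3-{3,5-bis(benzyloxy)-2-[2,4-bis(benzyloxy)-6-propylbenzoyl]phenyl}-2-oxopropyl)-2,2-dimethyl-4H-1,3-dioxin-4-one | CCCc1cc(OCc2ccccc2)cc(OCc2ccccc2)c1C(=O)c1c(OCc2ccccc2)cc(OCc2ccccc2)cc1CC(=O)CC1=CC(=O)OC(C)(C)O1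
F14 | step 13 | 6-{3,5-bis(benzyloxy)-2-[2,4-bis(benzyloxy)-6-propylbenzoyl]phenyl}hex-1-ene-1,3,5-trione | CCCc1cc(OCc2ccccc2)cc(OCc2ccccc2)c1C(=O)c1c(OCc2ccccc2)cc(OCc2ccccc2)cc1CC(=O)CC(=O)C=C=O
F15 | step 13 | 6-({3,5-bis(benzyloxy)-2-[2,4-bis(benzyloxy)-6-propylbenzoyl]phenyl}methyl)-4-hydroxy-2H-pyran-2-one | CCCc1cc(OCc2ccccc2)cc(OCc2ccccc2)c1C(=O)c1c(OCc2ccccc2)cc(OCc2ccccc2)cc1Cc1cc(O)cc(=O)o1
F16 | step 3 | 1-[2-(benzyloxy)ethyl]-2-bromo-3,5-dimethoxybenzene | COc1cc(OC)c(Br)c(CCOCc2ccccc2)c1
F17 | step 3 | {2-[2-(benzyloxy)ethyl]-4,6-dimethoxyphenyl}lithium | [Li]c1c(OC)cc(OC)cc1CCOCc1ccccc1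
A1 | alternative 1 | 1-(tert-butyldimethylsilyloxy)deca-3,6-diyn-5-one | CCCC#CC(=O)C#CCCO[Si](C)(C)C(C)(C)C
A2 | alternative 1 | 1,1-dimethoxy-3-(trimethylsilyloxy)buta-1,3-diene | COC(OC)=CC(=C)O[Si](C)(C)C
A3 | alternative 1 | {2-[2-(tert-butyldimethylsilyloxy)ethyl]-4-hydroxy-6-methoxyphenyl}(4-hydroxy-2-methoxy-6-propylphenyl)methanone | CCCc1cc(O)cc(OC)c1C(=O)c1c(OC)cc(O)cc1CCO[Si](C)(C)C(C)(C)C
A4 | alternative 2 | bis(2,4-dimethoxyphenyl)methanone | COc1ccc(C(=O)c2ccc(OC)cc2OC)c(OC)c1
A5 | alternative 2 | allyl acetate | CC(=O)OCC=C
A6 | alternative 2 | bis(2-allyl-4,6-dimethoxyphenyl)methanone | C=CCc1cc(OC)cc(OC)c1C(=O)c1c(OC)cc(OC)cc1CC=C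
A7 | alternative 3 | methyl 2-[2-(benzyloxy)ethyl]-7-methoxy-4-oxo-5-propyl-4H-chromene-3-carboxylate | CCCc1cc(OC)cc2oc(CCOCc3ccccc3)c(C(=O)OC)c(=O)c12
A8 | alternative 3 | 1-tert-butoxy-1,3-bis(trimethylsilyloxy)buta-1,3-diene | C=C(O[Si](C)(C)C)C=C(OC(C)(C)C)O[Si](C)(C)C
A9 | alternative 3 | tert-butyl 4-[2-(benzyloxy)ethyl]-2,6-dihydroxy-3-(2-hydroxy-4-methoxy-6-propylbenzoyl)benzoate | CCCc1cc(OC)cc(O)c1C(=O)c1c(O)c(C(=O)OC(C)(C)C)c(O)cc1CCOCc1ccccc1
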